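**Retrosynthetic overview**
1. Target 20 ⇒ ring-opened tricyclic lactone 17 + prenyl acetate: a dearomatizing palladium-catalysed prenylation at C6 is the last step and frees the acid.
2. Lactone 17 ⇒ chromanone 15 + (E)-hex-2-enal: a carbene-catalysed Michael addition/lactonisation at C8 sets the propyl-bearing centre.
3. Key disconnection, the pyranone O1–C2 bond: 15 ⇒ aryl methyl ketone 12 + acetone. Which ortho-hydroxyl closes this C–O bond fixes the constitution of the whole core.
4. 12 ⇒ 2',4',6'-trihydroxyacetophenone + cyclobutane aldehyde 9 (reductive alkylation); 9 ⇒ cyclobutenoate 5 + isopropenyl boronate ⇒ enamine + methyl acrylate.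
5. Ring order: cyclobutane, then pyranone, then a temporary lactone; the six-membered carbocycle is bought as an arene and dearomatized last.

Assumption: in the catalyst-controlled steps 3 and 7 the catalyst enantiomer named is the one expected to give the drawn configuration; if a test run shows the opposite sense, its commercially available mirror image is used. In step 8 a test run settles the choice between the two commercially available ligand enantiomers.

**Step 1**
Reactants: 1 4-(2-methylprop-1-en-1-yl)morpholine; 2 methyl acrylate
Product: 3 methyl 3,3-dimethyl-2-(morpholin-4-yl)cyclobutane-1-carboxylate (racemic cis/trans mixture)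
Conditions: MeCN, 85 °C (sealed tube), 48 h
Reagents that add atoms: none
Why: Thermal stepwise enamine–acrylate [2+2] cycloaddition (Brannock type): the enamine carbon adds to the acrylate CH2 and the ester enolate closes on the iminium carbon, which places the amine between the ester carbon and the gem-dimethyl carbon; the stereochemistry is irrelevant because it is erased in step 2.

**Step 2**
Reactants: 3 methyl 3,3-dimethyl-2-(morpholin-4-yl)cyclobutane-1-carboxylate
Product: 5 methyl 3,3-dimethylcyclobut-1-ene-1-carboxylate, via morpholinium triflate 4 (not isolated)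
Conditions: MeOTf (1.1 equiv), CH2Cl2, 0 → 25 °C; then K2CO3 (2 equiv), MeCN, 50 °C
Reagents that add atoms: none
Why: N-Methylation turns the amine into a leaving group and E1cB elimination follows; the only β-hydrogen is the one alpha to the ester, so only the conjugated cyclobutene can form (quaternisation/Hofmann-type elimination).

**Step 3**
Reactants: 5 methyl 3,3-dimethylcyclobut-1-ene-1-carboxylate; 6 2-isopropenyl-4,4,5,5-tetramethyl-1,3,2-dioxaborolane
Product: 8 methyl (1R,2R)-3,3-dimethyl-2-(prop-1-en-2-yl)cyclobutane-1-carboxylate, via C1-epimer mixture 7 (not isolated)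
Conditions: [RhCl(C2H4)2]2 (1.5 mol%), (S,S)-2,5-diphenylbicyclo[2.2.2]octa-2,5-diene (3.3 mol%), KOH (0.3 equiv), dioxane/H2O 10:1, 50 °C; then NaOMe (0.2 equiv), MeOH, 25 °C
Reagents that add atoms: none
Why: Rhodium-catalysed asymmetric conjugate addition (Hayashi–Miyaura type) of an alkenylboron reagent to a strained cyclobutenoate: the chiral diene on monovalent rhodium selects the face of alkenyl transfer and sets C2 as R, and methoxide equilibration through the ester enolate then sets C1 to the more stable trans (1R) arrangement.

**Step 4**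
Reactants: 8 methyl (1R,2R)-3,3-dimethyl-2-(prop-1-en-2-yl)cyclobutane-1-carboxylate
Product: 9 (1R,2R)-3,3-dimethyl-2-(prop-1-en-2-yl)cyclobutane-1-carbaldehyde
Conditions: i-Bu2AlH (1.05 equiv), CH2Cl2, −78 °C; aq. potassium sodium tartrate work-up; used as a solution (volatile)
Reagents that add atoms: none
Why: Partial ester reduction with diisobutylaluminium hydride stops at the aluminium hemiacetal at −78 °C and gives the aldehyde on work-up; both stereocentres are untouched and trans is also the thermodynamic arrangement at the alpha carbon.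

**Step 5**
Reactants: 9 (1R,2R)-3,3-dimethyl-2-(prop-1-en-2-yl)cyclobutane-1-carbaldehyde; 10 2',4',6'-trihydroxyacetophenone
Product: 12 1-(2,4,6-trihydroxy-3-{[(1S,2R)-3,3-dimethyl-2-(prop-1-en-2-yl)cyclobutyl]methyl}phenyl)ethan-1-one, via ortho-quinone methide 11 (not isolated)
Conditions: 10 (3 equiv), L-proline (20 mol%), Hantzsch ester (1.2 equiv), EtOH/CH2Cl2, 25 °C
Reagents that add atoms: none
Why: Organocatalytic three-component reductive alkylation: Knoevenagel-type condensation of the aldehyde with a nucleophilic ring carbon gives the ortho-quinone methide, which the Hantzsch ester reduces by hydride transfer; the two free ring carbons of 10 are equivalent, excess 10 suppresses double alkylation, and no new stereocentre is formed (the C1 descriptor changes from R to S only through priorities).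

**Step 6 (key step)**
Reactants: 12 1-(2,4,6-trihydroxy-3-{[(1S,2R)-3,3-dimethyl-2-(prop-1-en-2-yl)cyclobutyl]methyl}phenyl)ethan-1-one; 13 acetone
Product: 15 5,7-dihydroxy-2,2-dimethyl-6-{[(1S,2R)-3,3-dimethyl-2-(prop-1-en-2-yl)cyclobutyl]methyl}chroman-4-one, via open-chain enone 14 (not isolated)
Conditions: 13 (10 equiv), pyrrolidine (1.0 equiv), 2,4,6-triisopropylbenzoic acid (1.0 equiv), 4 Å MS, toluene, 40 °C
Reagents that add atoms: none
Why: Proposed new method: a site-selective Kabbe annulation in which the C–O bond-forming oxa-Michael closure chooses between the two ortho-hydroxyls. The pyrrolidinium/bulky-carboxylate pair condenses acetone onto the acetyl group (iminium-activated aldol, then loss of pyrrolidine) to give enone 14 while all phenols stay protonated, so the ketone remains locked in the buttressed hydrogen bond to the hydroxyl next to the cyclobutylmethyl group (that O–H cannot turn away from the carbonyl); the alkene terminus therefore lies beside the other ortho-hydroxyl, which is also the only one the hindered carboxylate base can reach, and 6-endo closure through it gives the 6-alkyl chromanone under kinetic control (no stereocentre is formed; the constitution of the core is). The closest known reaction types are the pyrrolidine-mediated Kabbe chromanone synthesis and the chalcone-to-flavanone cyclisation of 3'-alkyl-2',4',6'-trihydroxychalcones, which I recall favouring this sense only modestly.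

**Step 7**
Reactants: 15 5,7-dihydroxy-2,2-dimethyl-6-{[(1S,2R)-3,3-dimethyl-2-(prop-1-en-2-yl)cyclobutyl]methyl}chroman-4-one; 16 (E)-hex-2-enal
Product: 17 tricyclic lactone: chromanone 15 with a 4-propyl-3,4-dihydropyran-2-one ring fused across C7–C8 (lactone oxygen on C7, (R)-CH(propyl) on C8, 5-OH free)
Conditions: 16 (1.5 equiv), (5aS,10bR)-aminoindanol-derived N-mesityl triazolium chloride (10 mol%), DBU (20 mol%), 3,3',5,5'-tetra-tert-butyl-4,4'-diphenoquinone (1.2 equiv), 4 Å MS, toluene, 25 °C
Reagents that add atoms: none
Why: Oxidative N-heterocyclic carbene catalysis turns the enal into an α,β-unsaturated acyl azolium, which takes up the only free ring carbon (C8) in an enantioselective Michael addition and is then released by lactonisation on O7 (formal [3+3] annulation); the chiral triazolium shields one face so the propyl-bearing carbon is formed R.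

**Step 8**
Reactants: 17 tricyclic lactone; 18 3-methylbut-2-en-1-yl acetate (prenyl acetate)
Product: 20 (3R)-3-[(6R)-6-{[(1S,2R)-3,3-dimethyl-2-(prop-1-en-2-yl)cyclobutyl]methyl}-5-hydroxy-2,2-dimethyl-6-(3-methylbut-2-en-1-yl)-4,7-dioxo-3,4,6,7-tetrahydro-2H-chromen-8-yl]hexanoic acid (target CNP0358381.1), via ring-opened dilithium salt 19 (not isolated)
Conditions: LiOH (2.1 equiv), THF/H2O 10:1, 0 °C, 1 h; then Pd2(dba)3 (2.5 mol%), DACH-phenyl Trost ligand (7.5 mol%, the enantiomer that gives the 6R product), 18 (1.2 equiv), 0 → 25 °C; 1 M HCl to pH 3 at 0 °C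
Reagents that add atoms: lithium hydroxide, [Li+].[OH-]
Why: Hydroxide opens the aryl lactone to the carboxylate/phenoxide, and a zerovalent palladium–Trost ligand catalyst then delivers the π-prenyl unit to the ring carbon between the two oxygens that already carries the cyclobutylmethyl group (dearomatizing Tsuji–Trost asymmetric allylic alkylation). Attack through the unhindered CH2 terminus gives the linear prenyl group, the chiral ligand selects the ring face and sets C6 as R, O-prenylation is reversible under the catalyst, and the more hindered C8 (secondary alkyl) does not compete.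

**Compound list**
1 | 4-(2-methylprop-1-en-1-yl)morpholine | CC(C)=CN1CCOCC1 | starting material
2 | methyl acrylate | C=CC(=O)OC | starting material
3 | methyl 3,3-dimethyl-2-(morpholin-4-yl)cyclobutane-1-carboxylate (racemic, cis/trans mixture) | COC(=O)C1CC(C)(C)C1N2CCOCC2 | intermediate
4 | 4-[2-(methoxycarbonyl)-4,4-dimethylcyclobutyl]-4-methylmorpholin-4-ium triflate | COC(=O)C1CC(C)(C)C1[N+]2(C)CCOCC2.[O-]S(=O)(=O)C(F)(F)F | intermediate (not isolated)
5 | methyl 3,3-dimethylcyclobut-1-ene-1-carboxylate | COC(=O)C1=CC(C)(C)C1 | intermediate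
6 | 2-isopropenyl-4,4,5,5-tetramethyl-1,3,2-dioxaborolane | C=C(C)B1OC(C)(C)C(C)(C)O1 | starting material
7 | methyl (2R)-3,3-dimethyl-2-(prop-1-en-2-yl)cyclobutane-1-carboxylate, mixture of C1 epimers | C=C(C)[C@H]1C(C(=O)OC)CC1(C)C | intermediate (not isolated)
8 | methyl (1R,2R)-3,3-dimethyl-2-(prop-1-en-2-yl)cyclobutane-1-carboxylate (trans) | C=C(C)[C@H]1[C@H](C(=O)OC)CC1(C)C | intermediate
9 | (1R,2R)-3,3-dimethyl-2-(prop-1-en-2-yl)cyclobutane-1-carbaldehyde (trans) | C=C(C)[C@H]1[C@H](C=O)CC1(C)C | intermediate
10 | 2',4',6'-trihydroxyacetophenone | CC(=O)c1c(O)cc(O)cc1O | starting material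
11 | ortho-quinone methide from 9 and 10 (exocyclic alkene geometry not defined) | C=C(C)[C@H]1[C@H](C=C2C(=O)C(C(C)=O)=C(O)C=C2O)CC1(C)C | intermediate (not isolated)
12 | 1-(2,4,6-trihydroxy-3-{[(1S,2R)-3,3-dimethyl-2-(prop-1-en-2-yl)cyclobutyl]methyl}phenyl)ethan-1-one | C=C(C)[C@H]1[C@H](Cc2c(O)cc(O)c(C(C)=O)c2O)CC1(C)C | intermediate
13 | acetone | CC(C)=O | starting material
14 | 1-(2,4,6-trihydroxy-3-{[(1S,2R)-3,3-dimethyl-2-(prop-1-en-2-yl)cyclobutyl]methyl}phenyl)-3-methylbut-2-en-1-one | C=C(C)[C@H]1[C@H](Cc2c(O)cc(O)c(C(=O)C=C(C)C)c2O)CC1(C)C | intermediate (not isolated)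
15 | 5,7-dihydroxy-2,2-dimethyl-6-{[(1S,2R)-3,3-dimethyl-2-(prop-1-en-2-yl)cyclobutyl]methyl}chroman-4-one | C=C(C)[C@H]1[C@H](Cc2c(O)cc3OC(C)(C)CC(=O)c3c2O)CC1(C)C | intermediate
16 | (E)-hex-2-enal | CCC/C=C/C=O | starting material
17 | tricyclic lactone: 15 annulated at C8/O7 with a 3,4-dihydropyran-2-one ring bearing an (R)-configured propyl-substituted carbon on C8; 5-OH free | C=C(C)[C@H]1[C@H](Cc2c(O)c3C(=O)CC(C)(C)Oc3c4c2OC(=O)C[C@H]4CCC)CC1(C)C | intermediate
18 | 3-methylbut-2-en-1-yl acetate (prenyl acetate) | CC(=O)OCC=C(C)C | starting material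
19 | dilithium salt of (3R)-3-(5,7-dihydroxy-2,2-dimethyl-6-{[(1S,2R)-3,3-dimethyl-2-(prop-1-en-2-yl)cyclobutyl]methyl}-4-oxochroman-8-yl)hexanoic acid (carboxylate and 7-phenoxide) | C=C(C)[C@H]1[C@H](Cc2c(O)c3C(=O)CC(C)(C)Oc3c([C@H](CCC)CC(=O)[O-])c2[O-])CC1(C)C.[Li+].[Li+] | intermediate (not isolated)
20 | (3R)-3-[(6R)-6-{[(1S,2R)-3,3-dimethyl-2-(prop-1-en-2-yl)cyclobutyl]methyl}-5-hydroxy-2,2-dimethyl-6-(3-methylbut-2-en-1-yl)-4,7-dioxo-3,4,6,7-tetrahydro-2H-chromen-8-yl]hexanoic acid | C=C(C)[C@H]1[C@H](C[C@]2(CC=C(C)C)C(=O)C([C@H](CCC)CC(=O)O)=C3OC(C)(C)CC(=O)C3=C2O)CC1(C)C | target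

**Count**
Total steps: 8. Longest linear sequence: 8 (steps 1 to 8; compound 10 and the other building blocks are commercial).

**Three steps most likely to fail**

Step 6 (the proposed new step). The risk is closure through the other ortho-hydroxyl, which gives the 8-alkyl chromanone, or a poor ratio. The fallback uses known chemistry and reverses the order of ring closure and alkylation. It sets out from aldehyde 9. Phloroglucinol and 3,3-dimethylacrylic acid in MeSO3H/P2O5 at 70 °C give 5,7-dihydroxy-2,2-dimethylchroman-4-one F4 by Friedel–Crafts acylation/oxa-Michael closure on a symmetric arene, so the ring oxygen is unambiguous. F4 (in excess) is then reductively alkylated with 9 under the step 5 conditions (L-proline, Hantzsch ester). Attack is expected mainly at C6, the carbon flanked by two free hydroxyls, and the minor C8 isomer is removed by chromatography. The fallback comes back to the route at 15.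

Step 3. The β-carbon sits next to a quaternary centre, so the rhodium-catalysed addition may be slow or poorly selective. The fallback gives up asymmetric catalysis. It sets out from 5: isopropenylmagnesium bromide with CuBr·SMe2 and Me3SiCl in THF at −78 °C, followed by NaOMe equilibration, gives the racemic trans ester, that is 8 together with its enantiomer methyl (1S,2S)-3,3-dimethyl-2-(prop-1-en-2-yl)cyclobutane-1-carboxylate F1. Preparative chiral chromatography (SFC) separates the two, and the fallback comes back to the route at 8.

Step 8. The ligand has to choose a ring face far from the existing stereocentres, and the nucleophile is a polyanion in a wet solvent, so the ratio at C6 may be low. The fallback replaces catalyst control by an uncontrolled alkylation and separation. It sets out from 17: aqueous KOH opens the lactone and prenyl bromide at 0 °C (classical aqueous-alkali C-prenylation of acylphloroglucinols) gives 20 together with its C6 epimer (3R)-3-[(6S)-6-{[(1S,2R)-3,3-dimethyl-2-(prop-1-en-2-yl)cyclobutyl]methyl}-5-hydroxy-2,2-dimethyl-6-(3-methylbut-2-en-1-yl)-4,7-dioxo-3,4,6,7-tetrahydro-2H-chromen-8-yl]hexanoic acid F5. The two are diastereomers and are separated by preparative HPLC; the fallback comes back to the route at 20.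

**Further compounds**
F1 | step 3 | methyl (1S,2S)-3,3-dimethyl-2-(prop-1-en-2-yl)cyclobutane-1-carboxylate (enantiomer of 8) | C=C(C)[C@@H]1[C@@H](C(=O)OC)CC1(C)C
F4 | step 6 | 5,7-dihydroxy-2,2-dimethylchroman-4-one | CC1(C)CC(=O)c2c(O)cc(O)cc2O1
F5 | step 8 | (3R)-3-[(6S)-6-{[(1S,2R)-3,3-dimethyl-2-(prop-1-en-2-yl)cyclobutyl]methyl}-5-hydroxy-2,2-dimethyl-6-(3-methylbut-2-en-1-yl)-4,7-dioxo-3,4,6,7-tetrahydro-2H-chromen-8-yl]hexanoic acid (C6 epimer of 20) | C=C(C)[C@H]1[C@H](C[C@@]2(CC=C(C)C)C(=O)C([C@H](CCC)CC(=O)O)=C3OC(C)(C)CC(=O)C3=C2O)CC1(C)C
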